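Everything rests on opening ring D at C15–C16. Cathodic one-electron reduction of a formyl group on quaternary C8 gives a ketyl that adds 5-exo-dig to an ethynyl group on C13. One operation thus closes ring D, completes the bicyclo[3.2.1]octane of rings C and D, and delivers the 16-methylene-15-ol, one oxidation below the enone. The step exploits the cis-1,3 relationship of C15 (on C8) and C16 (on C13) across ring C: in the diaxial chair the two carbons are within bonding distance. The precursor is the finished ring A/spiro-δ-lactone/ring C tricycle with both acetates installed, C19 silylated, a non-enolisable aldehyde and a free terminal alkyne.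

Key step: step 22

Atom labels C1–C20 follow the ent-kaurane numbering of the target in every intermediate. TBS = tert-butyldimethylsilyl, TES = triethylsilyl, TBDPS = tert-butyldiphenylsilyl, TMS = trimethylsilyl.
Assumption: the oxazaborolidinium salt derived from (R)-diphenylprolinol is taken to expose the methacrolein face that leads to the (1R,2S) adduct of step 3; if the sense is the opposite, the equally available (S)-derived antipode is used in the same way.

Step 1
Reactants: 1 2-[(tert-butyldimethylsilyl)oxy]acetaldehyde; 2 1-(triphenyl-λ5-phosphanylidene)propan-2-one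
Product: 3 (E)-5-[(tert-butyldimethylsilyl)oxy]pent-3-en-2-one
Conditions: CH2Cl2, rt
Reagents that add atoms: none
Why: Wittig olefination with a stabilised acyl ylide, which should give the (E)-enone that already holds C2, C1, C10, C5 and C6.

Step 2
Reactants: 3 (E)-enone
Product: 4 (3E)-2,5-bis[(tert-butyldimethylsilyl)oxy]penta-1,3-diene
Conditions: TBSOTf, Et3N, Et2O, 0 °C
Reagents that add atoms: tert-butyldimethylsilyl trifluoromethanesulfonate, CC(C)(C)[Si](C)(C)OS(=O)(=O)C(F)(F)F
Why: Soft enolisation with a silyl triflate and a tertiary amine removes a proton from the methyl group (C2) and should give the cross-conjugated 2-silyloxydiene without touching the (E)-alkene.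

Step 3
Reactants: 4 silyloxydiene; 5 methacrolein (2-methylprop-2-enal)
Product: 6 (1R,2S)-4-[(tert-butyldimethylsilyl)oxy]-2-{[(tert-butyldimethylsilyl)oxy]methyl}-1-methylcyclohex-3-ene-1-carbaldehyde (ring A; CHO = C19 cis to CH2OTBS = C6; enol ether C1=C10)
Conditions: (R)-3,3-diphenyl-1-(2-methylphenyl)tetrahydro-1H,3H-pyrrolo[1,2-c][1,3,2]oxazaborole protonated with HN(SO2CF3)2 (10 mol %), CH2Cl2, −78 °C
Reagents that add atoms: none
Why: Enantioselective Lewis-acid-catalysed Diels–Alder reaction in which the 1-alkyl and 3-silyloxy groups both polarise the diene toward C2, so that C2 bonds to the CH2 of methacrolein (C3) and C5 to C4; the endo (formyl under the diene) transition state of the (E)-diene sets C19 cis to C6, and the shielded face of the bound aldehyde sets the absolute configuration at C4 and C5.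

Step 4
Reactants: 6 Diels–Alder adduct; 7 N,N-dimethylmethylideneammonium iodide (Eschenmoser's salt)
Product: 10 (1R,2R)-2-{[(tert-butyldimethylsilyl)oxy]methyl}-1-methyl-3-methylidene-4-oxocyclohexane-1-carbaldehyde, via Mannich base 8 (not isolated), via trimethylammonium iodide 9 (not isolated)
Conditions: 7, CH2Cl2, rt; MeI, Et2O, rt; sat. aq. NaHCO3/CH2Cl2, rt
Reagents that add atoms: none
Why: Regiospecific Mannich reaction of the silyl enol ether at C10, exhaustive methylation and E1cB elimination install C20 as an exocyclic methylene; the quaternary aldehyde cannot enolise and no stereocentre is formed.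

Step 5
Reactants: 10 keto aldehyde
Product: 11 (1S,3R,4R)-3-{[(tert-butyldimethylsilyl)oxy]methyl}-4-(hydroxymethyl)-4-methyl-2-methylidenecyclohexan-1-ol (O1, C6 and C19 all cis)
Conditions: NaBH4, CeCl3·7H2O, MeOH, −78 → 0 °C
Reagents that add atoms: none
Why: Luche 1,2-reduction of the enone, with the aldehyde reduced in the same pot; C1 is set because hydride reaches the carbonyl from the ring face opposite the C5 side chain (axial attack in the chair with C6 equatorial, and the only open face in the chair with C6 axial), which places O1 cis to C6.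

Step 6
Reactants: 11 diol
Product: 13 1-O-TES 19-O-TBDPS ether of 11, via C19 mono-TBDPS ether 12 (not isolated)
Conditions: TBDPSCl (1 equiv), imidazole, DMF, 0 °C; then TESCl, rt
Reagents that add atoms: tert-butyl(chloro)diphenylsilane, CC(C)(C)[Si](Cl)(c1ccccc1)c1ccccc1; chlorotriethylsilane, CC[Si](Cl)(CC)CC
Why: Sequential silylation in which the bulky chlorosilane selects the primary C19 hydroxy group over the secondary allylic one, giving three silyl ethers of graded lability (TES and TBS to be exchanged for acetate, TBDPS to stay to the end).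

Step 7
Reactants: 13 allylic silyl ether
Product: 14 C10–C20 spiro-epoxide of 13 (1-oxaspiro[2.5]octane; either C10 epimer)
Conditions: mCPBA, CH2Cl2/aq. NaHCO3 (two-phase), 0 °C
Reagents that add atoms: 3-chloroperbenzoic acid, OOC(=O)c1cccc(Cl)c1
Why: Prilezhaev epoxidation of the only alkene; the epoxide configuration does not matter because C10 becomes a planar radical in the next step.

Step 8
Reactants: 14 spiro-epoxide; 15 2,2,2-trifluoroethyl acrylate
Product: 17 saturated spirolactone (δ-lactone C20H2–O–C7(=O)–C8H2–C9H2 spiro-fused at C10 to ring A bearing 1-OTES, 4-CH3, 4-CH2OTBDPS and 5-CH2OTBS; C20 cis to O1, C6 and C19; C9 trans to them), via trifluoroethyl hydroxy ester 16 (not isolated)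
Conditions: Cp2TiCl2 (30 mol %), Zn dust, 2,4,6-collidine·HCl, THF, rt
Reagents that add atoms: none
Why: Reductive epoxide opening by Cp2TiCl (trivalent titanium) to the tertiary C10 radical, Giese addition to the acrylate and lactonisation of the C20 alkoxide on the activated ester; C10 is set because O1 and C6 on the flanking carbons and C19 on C4 all block one face, so C9 enters trans to them.

Step 9
Reactants: 17 saturated spirolactone
Product: 19 C8=C9 unsaturated spirolactone (5,6-dihydropyran-2-one; otherwise as 17), via C8 phenylselenide 18 (not isolated)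
Conditions: LDA, THF, −78 °C; PhSeBr, −78 °C; then H2O2 (30 %), pyridine, CH2Cl2, 0 °C → rt
Reagents that add atoms: none
Why: Enolate selenenylation and selenoxide syn-elimination, which can only remove a C9 hydrogen and so gives the endocyclic enoate; silyl ethers tolerate both stages.

Step 10
Reactants: 20 (but-3-en-1-yloxy)(tert-butyl)dimethylsilane; 21 (Z)-but-2-ene-1,4-diol
Product: 22 (E)-5-[(tert-butyldimethylsilyl)oxy]pent-2-en-1-ol
Conditions: second-generation Hoveyda–Grubbs catalyst (C31H38Cl2N2ORu, 2 mol %), excess 21, CH2Cl2, 40 °C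
Reagents that add atoms: none
Why: Olefin cross-metathesis of a terminal alkene with a symmetrical allylic diol should favour the (E)-allylic alcohol, and any (Z)-isomer is removed after step 11 as the diastereomeric cis-epoxide.

Step 11
Reactants: 22 (E)-allylic alcohol
Product: 23 [(2S,3S)-3-{2-[(tert-butyldimethylsilyl)oxy]ethyl}oxiran-2-yl]methanol
Conditions: Ti(OiPr)4 (10 mol %), L-(+)-diethyl tartrate (12 mol %), t-BuOOH, 4 Å molecular sieves, CH2Cl2, −20 °C
Reagents that add atoms: tert-butyl hydroperoxide, CC(C)(C)OO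
Why: Sharpless asymmetric epoxidation, in which the L-(+)-tartrate complex delivers oxygen to the face of an (E)-allylic alcohol that gives the (2S,3S)-epoxide.

Step 12
Reactants: 23 epoxy alcohol; 24 trimethylsilylacetylene
Product: 27 (2R,3S)-5-[(tert-butyldimethylsilyl)oxy]-3-[(trimethylsilyl)ethynyl]pentane-1,2-diol, via lithium acetylide 25 (not isolated), via diethylalkynylalane 26 (not isolated)
Conditions: 24, n-BuLi, toluene, 0 °C; Et2AlCl, 0 °C; then 23, 0 °C → rt; aq. potassium sodium tartrate
Reagents that add atoms: none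
Why: Alkoxide-directed opening of a 2,3-epoxy alcohol by an alkynylalane, which attacks the distal epoxide carbon with inversion and so sets C13 with its alkynyl group (C16, C17).

Step 13
Reactants: 27 1,2-diol
Product: 29 (S)-2-{2-[(tert-butyldimethylsilyl)oxy]ethyl}-4-(trimethylsilyl)but-3-yn-1-ol, via alkynyl aldehyde 28 (not isolated)
Conditions: NaIO4, THF/pH 7 buffer, 0 °C; then NaBH4, MeOH, 0 °C
Reagents that add atoms: none
Why: Malaprade glycol cleavage followed at once by borohydride reduction leaves C14 as CH2OH; the aldehyde is not stored, so the propargylic C13 centre should not epimerise.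

Step 14
Reactants: 29 primary alcohol
Product: 30 (S)-tert-butyl{[3-(chloromethyl)-5-(trimethylsilyl)pent-4-yn-1-yl]oxy}dimethylsilane
Conditions: PPh3, CCl4, CH2Cl2, 40 °C
Reagents that add atoms: tetrachloromethane, ClC(Cl)(Cl)Cl
Why: Appel chlorination under neutral conditions turns C14 into a latent leaving group that survives organometallic and enolate chemistry until iodide catalysis activates it.

Step 15
Reactants: 30 chloro silyl ether
Product: 31 (S)-[5-bromo-3-(chloromethyl)pent-1-yn-1-yl]trimethylsilane
Conditions: Ph3PBr2, CH2Cl2, 0 °C → rt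
Reagents that add atoms: dibromotriphenylphosphorane, BrP(Br)(c1ccccc1)(c1ccccc1)c1ccccc1
Why: Direct exchange of a primary silyl ether for bromide through an alkoxyphosphonium salt and SN2 displacement, so that no 4-halobutanol able to close to a tetrahydrofuran is ever set free.

Step 16
Reactants: 19 unsaturated spirolactone; 31 bromo chloride
Product: 34 C9-alkylated spirolactone (17 bearing at C9 the (S)-3-(chloromethyl)-5-(trimethylsilyl)pent-4-ynyl chain C11–C14/C16/C17; C11 on the lactone face syn to C1, H9 syn to C5), via Grignard reagent 32 (not isolated), via silyl ketene acetal 33 (not isolated)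
Conditions: 31, Mg, THF, rt; then CuBr·SMe2 (20 mol %), TMSCl, HMPA, 19, THF, −78 → −40 °C; then AcOH/H2O
Reagents that add atoms: none
Why: Copper-catalysed, chlorosilane-accelerated conjugate addition of a Grignard reagent (magnesium inserts at the C11 bromide and leaves the C14 chloride alone); C9 is set by approach from the lactone face flanked by C1 and C2, because the other face is screened by C5 with its CH2OTBS arm and by the C18 methyl group on quaternary C4.

Step 17
Reactants: 34 C9-alkylated spirolactone; 35 ethyl formate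
Product: 36 C8-hydroxymethylene (enolised C8-formyl) derivative of 34
Conditions: LDA, THF, −78 °C; 35 (excess), −78 → −20 °C; sat. aq. NH4Cl
Reagents that add atoms: none
Why: Crossed Claisen formylation of the lactone enolate introduces C15 and is driven by deprotonation of the product; at −78 °C acylation should outrun displacement of the primary chloride.

Step 18
Reactants: 36 hydroxymethylene lactone
Product: 37 tricyclic C8-formyl lactone (ring C closed by C8–C14; C14 cis to C11 on the lactone ring; C15 formyl cis to H9 and cis to the C13 alkynyl group across ring C; 1-OTES, 6-OTBS, 19-OTBDPS, C17-TMS)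
Conditions: Cs2CO3, NaI (20 mol %), DMF (high dilution), 60 °C
Reagents that add atoms: none
Why: 6-exo-tet cycloalkylation of the stabilised formyl-lactone enolate with Finkelstein-type iodide catalysis, where C-alkylation gives a six-membered ring and O-alkylation would need an eight-membered one; C8 is set because the tether on C9 reaches only the enolate face on which C11 lies, which makes the formyl group cis to H9 and, with the (S)-chain, cis to the alkynyl group on C13.

Step 19
Reactants: 37 tricyclic formyl lactone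
Product: 38 1,6-diol of 37 (19-OTBDPS and C17-TMS retained)
Conditions: HF·pyridine, pyridine, THF, 0 °C → rt
Reagents that add atoms: none
Why: Buffered acidic fluoride desilylation discriminates by silyl bulk, removing TES and TBS but not TBDPS, and avoids the basic media that would deformylate C8.

Step 20
Reactants: 38 1,6-diol
Product: 39 1,6-diacetate of 38
Conditions: Ac2O, pyridine, 4-(dimethylamino)pyridine (10 mol %), CH2Cl2, rt
Reagents that add atoms: acetic anhydride, CC(=O)OC(C)=O
Why: Nucleophile-catalysed acetylation of both free hydroxy groups, run directly after step 19 so that O1 has no time to translactonise onto C7.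

Step 21
Reactants: 39 diacetate
Product: 40 C8-formyl C13-ethynyl spirolactone (1,6-diacetate, 19-OTBDPS; configuration at C1, C4, C5, C8, C9, C10 and C13 as in the target)
Conditions: AgNO3 (10 mol %), acetone/H2O, rt, dark
Reagents that add atoms: none
Why: Silver-catalysed protiodesilylation of a 1-trimethylsilylalkyne runs at neutral pH, so the acetates, the aldehyde and the TBDPS ether should all survive.

Step 22
Reactants: 40 formyl ethynyl spirolactone
Product: 41 16-methylene-15-ol (ring D closed; both C15 epimers; 1,6-diacetate, 19-OTBDPS)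
Conditions: Sn cathode, Pt anode, divided cell (glass frit), Et4NOTs (0.3 M), DMF/2-propanol, constant current, ca. 2.2 F/mol, 0–5 °C, N2; then pH 7 phosphate buffer
Reagents that add atoms: none
Why: Electron transfer from the tin cathode to the non-enolisable C15 aldehyde, the most easily reduced group present, gives a ketyl radical anion that adds to C16 of the ethynyl group; the C17 vinyl radical is then reduced and protonated (or abstracts hydrogen from 2-propanol) to the exocyclic methylene, and the alkoxide is protonated by the alcohol. The closest known reaction type is the electroreductive (or SmI2-mediated) carbonyl–alkyne cyclisation that gives 2-methylenecyclopentanols. Ring D closes in the 5-exo-dig mode, which at the same time completes the bicyclo[3.2.1]octane. The only new stereocentre, C15, is not controlled and need not be, because step 23 removes it; C8 and C13 are fixed beforehand and their cis relationship allows only the bridged product. The step needs selectivity for the aldehyde over lactone, acetates and alkyne, which the reduction potentials secure, and it needs cyclisation to be faster than a second electron transfer, pinacol coupling or base-induced deformylation. The neopentyl aldehyde resists dimerisation, the weakly acidic proton donor keeps the ketyl alive long enough for the cis-fused ring C to flip into the chair with C15 and C16 both axial, and low temperature with charge control limits alkoxide build-up.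

Step 23
Reactants: 41 allylic alcohol
Product: 42 15-oxo-16-ene (isodojaponin D 19-O-TBDPS ether)
Conditions: Dess–Martin periodinane, CH2Cl2, 0 °C → rt
Reagents that add atoms: none
Why: Dess–Martin oxidation of the only free hydroxy group converges both C15 epimers on the α-methylene cyclopentanone under mild, non-basic conditions.

Step 24
Reactants: 42 silyl ether
Product: 43 isodojaponin D
Conditions: HF·pyridine (excess), THF, 0 °C → rt
Reagents that add atoms: none
Why: Acidic fluoride cleavage of the primary TBDPS ether frees O19 without a basic or strongly nucleophilic species, so conjugate addition to C17 and acetyl migration should both be avoided.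

Compound list
1 | 2-[(tert-butyldimethylsilyl)oxy]acetaldehyde | O=CCO[Si](C)(C)C(C)(C)C | starting material
2 | 1-(triphenyl-λ5-phosphanylidene)propan-2-one | CC(=O)C=P(c1ccccc1)(c1ccccc1)c1ccccc1 | starting material
3 | (E)-5-[(tert-butyldimethylsilyl)oxy]pent-3-en-2-one | CC(=O)/C=C/CO[Si](C)(C)C(C)(C)C | intermediate
4 | (3E)-2,5-bis[(tert-butyldimethylsilyl)oxy]penta-1,3-diene | C=C(O[Si](C)(C)C(C)(C)C)/C=C/CO[Si](C)(C)C(C)(C)C | intermediate
5 | methacrolein | C=C(C)C=O | starting material
6 | (1R,2S)-4-(TBS-oxy)-2-(TBS-oxymethyl)-1-methylcyclohex-3-ene-1-carbaldehyde | O=C[C@]1(C)CCC(O[Si](C)(C)C(C)(C)C)=C[C@@H]1CO[Si](C)(C)C(C)(C)C | intermediate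
7 | N,N-dimethylmethylideneammonium iodide | C=[N+](C)C.[I-] | starting material
8 | C10 dimethylaminomethyl ketone (Mannich base) | O=C[C@]1(C)CCC(=O)C(CN(C)C)[C@@H]1CO[Si](C)(C)C(C)(C)C | intermediate
9 | C10 trimethylammoniomethyl ketone iodide | O=C[C@]1(C)CCC(=O)C(C[N+](C)(C)C)[C@@H]1CO[Si](C)(C)C(C)(C)C.[I-] | intermediate
10 | (1R,2R)-2-(TBS-oxymethyl)-1-methyl-3-methylidene-4-oxocyclohexane-1-carbaldehyde | O=C[C@]1(C)CCC(=O)C(=C)[C@@H]1CO[Si](C)(C)C(C)(C)C | intermediate
11 | (1S,3R,4R)-3-(TBS-oxymethyl)-4-(hydroxymethyl)-4-methyl-2-methylidenecyclohexan-1-ol | OC[C@]1(C)CC[C@H](O)C(=C)[C@@H]1CO[Si](C)(C)C(C)(C)C | intermediate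
12 | 19-O-TBDPS ether of 11 | CC(C)(C)[Si](c2ccccc2)(c3ccccc3)OC[C@]1(C)CC[C@H](O)C(=C)[C@@H]1CO[Si](C)(C)C(C)(C)C | intermediate
13 | 1-O-TES 19-O-TBDPS ether of 11 | CC(C)(C)[Si](c2ccccc2)(c3ccccc3)OC[C@]1(C)CC[C@H](O[Si](CC)(CC)CC)C(=C)[C@@H]1CO[Si](C)(C)C(C)(C)C | intermediate
14 | C10–C20 spiro-epoxide of 13 (C10 epimers) | CC(C)(C)[Si](c2ccccc2)(c3ccccc3)OC[C@]1(C)CC[C@H](O[Si](CC)(CC)CC)C4(CO4)[C@@H]1CO[Si](C)(C)C(C)(C)C | intermediate
15 | 2,2,2-trifluoroethyl acrylate | C=CC(=O)OCC(F)(F)F | starting material
16 | trifluoroethyl 3-(ring A C10)-propanoate with free C20 hydroxymethyl | O=C(CC[C@]1(CO)[C@@H](O[Si](CC)(CC)CC)CC[C@@](C)(CO[Si](c2ccccc2)(c3ccccc3)C(C)(C)C)[C@H]1CO[Si](C)(C)C(C)(C)C)OCC(F)(F)F | intermediate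
17 | saturated spirolactone | O=C1CC[C@]2(CO1)[C@@H](O[Si](CC)(CC)CC)CC[C@@](C)(CO[Si](c3ccccc3)(c4ccccc4)C(C)(C)C)[C@H]2CO[Si](C)(C)C(C)(C)C | intermediate
18 | C8 phenylselenyl spirolactone | O=C1C([Se]c5ccccc5)C[C@]2(CO1)[C@@H](O[Si](CC)(CC)CC)CC[C@@](C)(CO[Si](c3ccccc3)(c4ccccc4)C(C)(C)C)[C@H]2CO[Si](C)(C)C(C)(C)C | intermediate
19 | C8=C9 unsaturated spirolactone | O=C1C=C[C@]2(CO1)[C@@H](O[Si](CC)(CC)CC)CC[C@@](C)(CO[Si](c3ccccc3)(c4ccccc4)C(C)(C)C)[C@H]2CO[Si](C)(C)C(C)(C)C | intermediate
20 | (but-3-en-1-yloxy)(tert-butyl)dimethylsilane | C=CCCO[Si](C)(C)C(C)(C)C | starting material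
21 | (Z)-but-2-ene-1,4-diol | OC/C=C\CO | starting material
22 | (E)-5-[(tert-butyldimethylsilyl)oxy]pent-2-en-1-ol | OC/C=C/CCO[Si](C)(C)C(C)(C)C | intermediate
23 | [(2S,3S)-3-{2-[(tert-butyldimethylsilyl)oxy]ethyl}oxiran-2-yl]methanol | OC[C@@H]1O[C@H]1CCO[Si](C)(C)C(C)(C)C | intermediate
24 | trimethylsilylacetylene | C#C[Si](C)(C)C | starting material
25 | lithium (trimethylsilyl)acetylide | [Li]C#C[Si](C)(C)C | intermediate
26 | diethyl[(trimethylsilyl)ethynyl]aluminium | CC[Al](CC)C#C[Si](C)(C)C | intermediate
27 | (2R,3S)-5-(TBS-oxy)-3-[(trimethylsilyl)ethynyl]pentane-1,2-diol | OC[C@H](O)[C@H](C#C[Si](C)(C)C)CCO[Si](C)(C)C(C)(C)C | intermediate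
28 | (S)-2-[2-(TBS-oxy)ethyl]-4-(trimethylsilyl)but-3-ynal | O=C[C@H](C#C[Si](C)(C)C)CCO[Si](C)(C)C(C)(C)C | intermediate
29 | (S)-2-[2-(TBS-oxy)ethyl]-4-(trimethylsilyl)but-3-yn-1-ol | OC[C@H](C#C[Si](C)(C)C)CCO[Si](C)(C)C(C)(C)C | intermediate
30 | (S)-tert-butyl{[3-(chloromethyl)-5-(trimethylsilyl)pent-4-yn-1-yl]oxy}dimethylsilane | ClC[C@H](C#C[Si](C)(C)C)CCO[Si](C)(C)C(C)(C)C | intermediate
31 | (S)-[5-bromo-3-(chloromethyl)pent-1-yn-1-yl]trimethylsilane | ClC[C@H](C#C[Si](C)(C)C)CCBr | intermediate
32 | (S)-[3-(chloromethyl)-5-(trimethylsilyl)pent-4-yn-1-yl]magnesium bromide | ClC[C@H](C#C[Si](C)(C)C)CC[Mg]Br | intermediate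
33 | C7 trimethylsilyl ketene acetal of 34 | C[Si](C)(C)OC1=C[C@@H](CC[C@H](CCl)C#C[Si](C)(C)C)[C@]2(CO1)[C@@H](O[Si](CC)(CC)CC)CC[C@@](C)(CO[Si](c3ccccc3)(c4ccccc4)C(C)(C)C)[C@H]2CO[Si](C)(C)C(C)(C)C | intermediate
34 | C9-alkylated spirolactone | O=C1C[C@@H](CC[C@H](CCl)C#C[Si](C)(C)C)[C@]2(CO1)[C@@H](O[Si](CC)(CC)CC)CC[C@@](C)(CO[Si](c3ccccc3)(c4ccccc4)C(C)(C)C)[C@H]2CO[Si](C)(C)C(C)(C)C | intermediate
35 | ethyl formate | CCOC=O | starting material
36 | C8-hydroxymethylene lactone | O=C1C(=CO)[C@@H](CC[C@H](CCl)C#C[Si](C)(C)C)[C@]2(CO1)[C@@H](O[Si](CC)(CC)CC)CC[C@@](C)(CO[Si](c3ccccc3)(c4ccccc4)C(C)(C)C)[C@H]2CO[Si](C)(C)C(C)(C)C | intermediate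
37 | tricyclic C8-formyl lactone (1-OTES, 6-OTBS, 19-OTBDPS, C17-TMS) | O=C[C@]12C[C@H](C#C[Si](C)(C)C)CC[C@H]1[C@]1(COC2=O)[C@@H](O[Si](CC)(CC)CC)CC[C@@](C)(CO[Si](c3ccccc3)(c4ccccc4)C(C)(C)C)[C@H]1CO[Si](C)(C)C(C)(C)C | intermediate
38 | 1,6-diol | O=C[C@]12C[C@H](C#C[Si](C)(C)C)CC[C@H]1[C@]1(COC2=O)[C@@H](O)CC[C@@](C)(CO[Si](c3ccccc3)(c4ccccc4)C(C)(C)C)[C@H]1CO | intermediate
39 | 1,6-diacetate (C17-TMS) | O=C[C@]12C[C@H](C#C[Si](C)(C)C)CC[C@H]1[C@]1(COC2=O)[C@@H](OC(C)=O)CC[C@@](C)(CO[Si](c3ccccc3)(c4ccccc4)C(C)(C)C)[C@H]1COC(C)=O | intermediate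
40 | C8-formyl C13-ethynyl spirolactone | O=C[C@]12C[C@H](C#C)CC[C@H]1[C@]1(COC2=O)[C@@H](OC(C)=O)CC[C@@](C)(CO[Si](c3ccccc3)(c4ccccc4)C(C)(C)C)[C@H]1COC(C)=O | intermediate
41 | 16-methylene-15-ol (C15 epimers) | C=C1C(O)[C@]23C[C@H]1CC[C@H]2[C@]1(COC3=O)[C@@H](OC(C)=O)CC[C@@](C)(CO[Si](c4ccccc4)(c5ccccc5)C(C)(C)C)[C@H]1COC(C)=O | intermediate
42 | isodojaponin D 19-O-TBDPS ether | C=C1C(=O)[C@]23C[C@H]1CC[C@H]2[C@]1(COC3=O)[C@@H](OC(C)=O)CC[C@@](C)(CO[Si](c4ccccc4)(c5ccccc5)C(C)(C)C)[C@H]1COC(C)=O | intermediate
43 | isodojaponin D (1S,4R,5R,8S,9S,10S,13R) | C=C1C(=O)[C@]23C[C@H]1CC[C@H]2[C@]1(COC3=O)[C@@H](OC(C)=O)CC[C@@](C)(CO)[C@H]1COC(C)=O | target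

Total step count: 24. Longest linear sequence: 18 (steps 1–9 and 16–24). The chain fragment (steps 10–15) is made in parallel.

Steps most likely to fail

Step 22. The ketyl may take up a second electron and a proton before ring C has flipped into the diaxial chair. Electrogenerated alkoxide may also cause deformylation of the substrate or retro-aldol opening of the product. The fallback replaces the short-lived radical by a persistent organometallic nucleophile. It sets out from 40, which is treated with NaI, TMSCl and water in MeCN (Markovnikov addition of HI to the alkyne) to give the C16 iodoalkene F1. An intramolecular Nozaki–Hiyama–Kishi reaction (CrCl2 in excess, NiCl2 1 mol %, DMF, rt) then adds the alkenylchromium species to the C15 aldehyde. This forms the same C15–C16 bond and returns to the route at 41.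

Step 16. Addition at the neopentyl C9 may be sluggish, and facial selectivity may be poor because O1 and C6 flank C9 in a similar way. The fallback changes the control element by making C1 trigonal. It sets out from 19. The secondary TES ether is removed with pyridinium p-toluenesulfonate in EtOH at 0 °C to give the C1 alcohol F2, and Dess–Martin oxidation gives the C1 ketone F3, whose C1 side carries neither hydrogen nor silyl group. Grignard reagent 32 under the copper-catalysed conditions of step 16 gives the C9-alkylated ketone F4. NaBH4 then attacks C1 from the face opposite axial C20 to give the equatorial C1 alcohol F5, and TESCl with imidazole returns to the route at 34.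

Step 18. Displacement at the β-branched primary chloride may be slower than loss of the formyl group by retro-Claisen cleavage with adventitious hydroxide. The fallback reverses the order of the two bond formations at C8 and bypasses step 17. It sets out from 34. NaI in acetone gives the C14 iodide F6, and KHMDS in THF (−78 → 0 °C) closes ring C through the more reactive lactone enolate to give the cis-fused lactone with hydrogen on C8, F7. LDA followed by monomeric formaldehyde alkylates the ring-fusion enolate with retention of the cis fusion to give the C8 hydroxymethyl lactone F8. Dess–Martin oxidation returns to the route at 37.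

Further compounds
F1 | step 22 | C8-formyl C13-(1-iodoethenyl) spirolactone (40 with C16(I)=C17H2) | O=C[C@]12C[C@H](C(I)=C)CC[C@H]1[C@]1(COC2=O)[C@@H](OC(C)=O)CC[C@@](C)(CO[Si](c3ccccc3)(c4ccccc4)C(C)(C)C)[C@H]1COC(C)=O
F2 | step 16 | unsaturated spirolactone with free C1 hydroxy group | O=C1C=C[C@]2(CO1)[C@@H](O)CC[C@@](C)(CO[Si](c3ccccc3)(c4ccccc4)C(C)(C)C)[C@H]2CO[Si](C)(C)C(C)(C)C
F3 | step 16 | unsaturated spirolactone C1 ketone | O=C1C=C[C@]2(CO1)C(=O)CC[C@@](C)(CO[Si](c3ccccc3)(c4ccccc4)C(C)(C)C)[C@H]2CO[Si](C)(C)C(C)(C)C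
F4 | step 16 | C9-alkylated spirolactone C1 ketone | O=C1C[C@@H](CC[C@H](CCl)C#C[Si](C)(C)C)[C@]2(CO1)C(=O)CC[C@@](C)(CO[Si](c3ccccc3)(c4ccccc4)C(C)(C)C)[C@H]2CO[Si](C)(C)C(C)(C)C
F5 | step 16 | C9-alkylated spirolactone C1 alcohol | O=C1C[C@@H](CC[C@H](CCl)C#C[Si](C)(C)C)[C@]2(CO1)[C@@H](O)CC[C@@](C)(CO[Si](c3ccccc3)(c4ccccc4)C(C)(C)C)[C@H]2CO[Si](C)(C)C(C)(C)C
F6 | step 18 | C14 iodide of 34 | O=C1C[C@@H](CC[C@H](CI)C#C[Si](C)(C)C)[C@]2(CO1)[C@@H](O[Si](CC)(CC)CC)CC[C@@](C)(CO[Si](c3ccccc3)(c4ccccc4)C(C)(C)C)[C@H]2CO[Si](C)(C)C(C)(C)C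
F7 | step 18 | ring C closed cis-fused lactone with hydrogen on C8 | [C@H]12C[C@H](C#C[Si](C)(C)C)CC[C@H]1[C@]1(COC2=O)[C@@H](O[Si](CC)(CC)CC)CC[C@@](C)(CO[Si](c3ccccc3)(c4ccccc4)C(C)(C)C)[C@H]1CO[Si](C)(C)C(C)(C)C
F8 | step 18 | C8 hydroxymethyl lactone | OC[C@]12C[C@H](C#C[Si](C)(C)C)CC[C@H]1[C@]1(COC2=O)[C@@H](O[Si](CC)(CC)CC)CC[C@@](C)(CO[Si](c3ccccc3)(c4ccccc4)C(C)(C)C)[C@H]1CO[Si](C)(C)C(C)(C)C
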